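**Retrosynthetic overview**
1. Target ⇐ desilylation/ester hydrolysis ⇐ C5 acrylate installed by C–H borylation and oxidative Heck coupling on a 5-unsubstituted 7-methoxy-2,3-dihydrobenzofuran.
2. Key disconnection: the benzofuran benzene ring and the dihydrofuran ring are made together by a gold-catalysed furan–yne cycloisomerisation of a 2-(furan-2-yl)ethyl alkynyl ether. Furan C2–C5 become C3a–C6, the two alkyne carbons become C7a/C7, and the furan oxygen becomes the 7-OH.
3. Alkynyl ether ⇐ secondary benzylic alcohol + trichloroethylene; C2 and C3 are already set in the open chain and are not touched by the ring formation.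
4. Stereodiad ⇐ Evans syn-aldol of an (R)-N-(2-furylacetyl)oxazolidinone with O-TIPS-vanillin, then reductive auxiliary removal.
5. Ring order: vanillin's arene and a sacrificial furan are bought; the benzene ring and the O-heterocycle of the benzofuran form in one step (step 7).

Assumption: the SMILES encodes the (2R,3S)-trans isomer by CIP analysis, and that enantiomer is the one made.

---

**Step 1**
Reactants: 1, vanillin
Product: 3, 3-methoxy-4-[(triisopropylsilyl)oxy]benzaldehyde
Conditions: TIPSCl, imidazole, DMF, rt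
Reagents that add atoms: 2, triisopropylsilyl chloride, CC(C)[Si](Cl)(C(C)C)C(C)C
Why: Phenol silylation; the bulky aryl TIPS ether survives KH, n-BuLi and Lewis acids, has no unhindered aryl C–H for the later borylation, and is less electron-donating than an alkyl ether.

**Step 2**
Reactants: 4, 2-furylacetic acid; 5, (R)-4-benzyloxazolidin-2-one
Product: 6, (R)-4-benzyl-3-[2-(furan-2-yl)acetyl]oxazolidin-2-one
Conditions: PivCl, Et3N, THF, −20 °C; then 5, LiCl, rt
Reagents that add atoms: none (only reactants 4 and 5)
Why: Mixed-anhydride N-acylation of the Evans auxiliary, routine for arylacetic acids.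

**Step 3**
Reactants: 6, (R)-N-(2-furylacetyl)oxazolidinone; 3, O-TIPS-vanillin
Product: 7, (4R)-4-benzyl-3-[(2S,3R)-2-(furan-2-yl)-3-hydroxy-3-{3-methoxy-4-[(triisopropylsilyl)oxy]phenyl}propanoyl]oxazolidin-2-one
Conditions: Bu2BOTf, iPr2NEt, CH2Cl2, 0 °C; then 3, −78 → 0 °C; pH 7 buffer/MeOH/H2O2, 0 °C
Reagents that add atoms: none
Why: Evans syn-aldol; the Z-boron enolate reacts through a Zimmerman–Traxler chair and the (R)-auxiliary sets both stereocentres as (2S,3R), the syn diad that maps onto the trans-(2R,3S) ring.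

**Step 4**
Reactants: 7, aldol adduct
Product: 8, (1R,2S)-2-(furan-2-yl)-1-{3-methoxy-4-[(triisopropylsilyl)oxy]phenyl}propane-1,3-diol
Conditions: LiBH4, MeOH (1 equiv), THF, 0 °C
Reagents that add atoms: none
Why: Reductive cleavage of the N-acyl oxazolidinone to the primary alcohol under mild, weakly basic conditions that avoid retro-aldol and α-epimerisation (auxiliary recovered).

**Step 5**
Reactants: 8, diol
Product: 9, (1R,2S)-2-(furan-2-yl)-1-{3-methoxy-4-[(triisopropylsilyl)oxy]phenyl}-3-[(triisopropylsilyl)oxy]propan-1-ol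
Conditions: TIPSCl (1.1 equiv), imidazole, CH2Cl2, 0 °C
Reagents that add atoms: 2, triisopropylsilyl chloride, CC(C)[Si](Cl)(C(C)C)C(C)C
Why: Sterically controlled silylation of the primary over the hindered secondary benzylic alcohol; TIPS is chosen because it migrates far less readily than TBS under the basic next step.

**Step 6**
Reactants: 9, secondary alcohol
Product: 11, 2-[(1S,2R)-2-(ethynyloxy)-2-{3-methoxy-4-[(triisopropylsilyl)oxy]phenyl}-1-{[(triisopropylsilyl)oxy]methyl}ethyl]furan (benzylic O-alkynyl carbon R, furyl-bearing carbon S; same spatial arrangement as 9)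
Conditions: KH, THF, 0 °C; Cl2C=CHCl, rt; then n-BuLi (2.5 equiv), −78 → −40 °C; MeOH quench; kept cold and used directly
Reagents that add atoms: 10, trichloroethylene, ClC=C(Cl)Cl
Why: Greene alkynyl ether synthesis; the alkoxide adds to in-situ dichloroacetylene to give the 1,2-dichlorovinyl ether, which n-BuLi converts by elimination and Cl–Li exchange into the lithium alkynyl ether, with no bond to either stereocentre broken.

**Step 7 (key step)**
Reactants: 11, furyl alkynyl ether
Product: 12, (2R,3S)-2-{3-methoxy-4-[(triisopropylsilyl)oxy]phenyl}-3-{[(triisopropylsilyl)oxy]methyl}-2,3-dihydro-1-benzofuran-7-ol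
Conditions: IPrAuCl/AgNTf2 (2 mol %), CH2Cl2, −20 °C → rt
Reagents that add atoms: none (isomerisation)
Why: Gold-catalysed furan–yne phenol synthesis (Hashmi type, alkynyl-ether variant, here on a substituted tether): furan C2 attacks the gold-activated O-bearing alkyne carbon 5-exo, the cyclopropyl carbenoid opens to a dienal carbenoid, and closure via oxepine/arene oxide gives the phenol with OH ortho to the ring oxygen, forming both rings while the existing stereocentres are untouched.

**Step 8**
Reactants: 12, 7-hydroxy-dihydrobenzofuran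
Product: 14, (2R,3S)-7-methoxy-2-{3-methoxy-4-[(triisopropylsilyl)oxy]phenyl}-3-{[(triisopropylsilyl)oxy]methyl}-2,3-dihydro-1-benzofuran
Conditions: MeOH, PPh3, DIAD, THF, 0 °C → rt
Reagents that add atoms: 13, methanol, CO
Why: Mitsunobu O-methylation of the only free phenol under neutral conditions, so the aryl TIPS ether cannot be cleaved and methylated.

**Step 9**
Reactants: 14, 7-methoxy-dihydrobenzofuran
Product: 16, (2R,3S)-7-methoxy-2-{3-methoxy-4-[(triisopropylsilyl)oxy]phenyl}-5-(4,4,5,5-tetramethyl-1,3,2-dioxaborolan-2-yl)-3-{[(triisopropylsilyl)oxy]methyl}-2,3-dihydro-1-benzofuran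
Conditions: [Ir(cod)OMe]2 (1.5 mol %), dtbpy (3 mol %), B2pin2 (0.7 equiv), THF, 70 °C
Reagents that add atoms: 15, bis(pinacolato)diboron, CC1(C)OB(OC1(C)C)B1OC(C)(C)C(C)(C)O1
Why: Sterically controlled iridium-catalysed aromatic C–H borylation; C5–H is the only aryl C–H in the molecule without an ortho substituent, and every C–H on the other ring is flanked by OTIPS, OMe or the benzylic carbon.

**Step 10**
Reactants: 16, aryl boronate
Product: 18, methyl (E)-3-[(2R,3S)-7-methoxy-2-{3-methoxy-4-[(triisopropylsilyl)oxy]phenyl}-3-{[(triisopropylsilyl)oxy]methyl}-2,3-dihydro-1-benzofuran-5-yl]prop-2-enoate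
Conditions: methyl acrylate, Pd(OAc)2 (5 mol %), neocuproine, O2 (1 atm), DMF, 50 °C
Reagents that add atoms: 17, methyl acrylate, C=CC(=O)OC
Why: Oxidative (boron) Heck reaction; transmetalation to Pd(II), syn-insertion and β-hydride elimination give the E-cinnamate, with O2 reoxidising Pd(0).

**Step 11**
Reactants: 18, bis-TIPS methyl ester
Product: 19, (E)-3-[(2R,3S)-2-(4-hydroxy-3-methoxyphenyl)-3-(hydroxymethyl)-7-methoxy-2,3-dihydro-1-benzofuran-5-yl]prop-2-enoic acid (target)
Conditions: TBAF, THF, rt; then LiOH, THF/H2O, rt; acidify to pH 3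
Reagents that add atoms: lithium hydroxide/water, [Li+].[OH-] and O (the carboxyl OH oxygen)
Why: Fluoride cleavage of both silyl ethers followed in the same pot by ester saponification; C3 carries no carbonyl so it cannot epimerise, and any reversible quinone-methide opening at C2 recloses to the trans ring.

---

**Compound list**
1 | vanillin | O=Cc1ccc(O)c(OC)c1 | starting material
2 | triisopropylsilyl chloride | CC(C)[Si](Cl)(C(C)C)C(C)C | starting material
3 | 3-methoxy-4-[(triisopropylsilyl)oxy]benzaldehyde | COc1cc(C=O)ccc1O[Si](C(C)C)(C(C)C)C(C)C | intermediate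
4 | 2-furylacetic acid | OC(=O)Cc1ccco1 | starting material
5 | (R)-4-benzyloxazolidin-2-one | O=C1N[C@H](Cc2ccccc2)CO1 | starting material
6 | (R)-4-benzyl-3-[2-(furan-2-yl)acetyl]oxazolidin-2-one | O=C(Cc1ccco1)N1C(=O)OC[C@H]1Cc1ccccc1 | intermediate
7 | (2S,3R)-syn aldol adduct on the (R)-auxiliary | COc1cc([C@H](O)[C@H](C(=O)N2C(=O)OC[C@H]2Cc2ccccc2)c2ccco2)ccc1O[Si](C(C)C)(C(C)C)C(C)C | intermediate
8 | (1R,2S)-2-(furan-2-yl)-1-aryl-propane-1,3-diol | COc1cc([C@H](O)[C@H](CO)c2ccco2)ccc1O[Si](C(C)C)(C(C)C)C(C)C | intermediate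
9 | (1R,2S) primary-TIPS secondary alcohol | COc1cc([C@H](O)[C@H](CO[Si](C(C)C)(C(C)C)C(C)C)c2ccco2)ccc1O[Si](C(C)C)(C(C)C)C(C)C | intermediate
10 | trichloroethylene | ClC=C(Cl)Cl | starting material
11 | furyl alkynyl ether (benzylic C R, furyl C S) | COc1cc([C@H](OC#C)[C@H](CO[Si](C(C)C)(C(C)C)C(C)C)c2ccco2)ccc1O[Si](C(C)C)(C(C)C)C(C)C | intermediate
12 | (2R,3S)-7-hydroxy-2,3-dihydrobenzofuran, bis-TIPS | COc1cc([C@@H]2Oc3c(O)cccc3[C@H]2CO[Si](C(C)C)(C(C)C)C(C)C)ccc1O[Si](C(C)C)(C(C)C)C(C)C | intermediate
13 | methanol | CO | starting material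
14 | (2R,3S)-7-methoxy-2,3-dihydrobenzofuran, bis-TIPS | COc1cc([C@@H]2Oc3c(OC)cccc3[C@H]2CO[Si](C(C)C)(C(C)C)C(C)C)ccc1O[Si](C(C)C)(C(C)C)C(C)C | intermediate
15 | bis(pinacolato)diboron | CC1(C)OB(OC1(C)C)B1OC(C)(C)C(C)(C)O1 | starting material
16 | (2R,3S)-5-Bpin-7-methoxy-2,3-dihydrobenzofuran, bis-TIPS | COc1cc([C@@H]2Oc3c(OC)cc(B4OC(C)(C)C(C)(C)O4)cc3[C@H]2CO[Si](C(C)C)(C(C)C)C(C)C)ccc1O[Si](C(C)C)(C(C)C)C(C)C | intermediate
17 | methyl acrylate | C=CC(=O)OC | starting material
18 | (2R,3S) methyl (E)-cinnamate, bis-TIPS | COc1cc([C@@H]2Oc3c(OC)cc(/C=C/C(=O)OC)cc3[C@H]2CO[Si](C(C)C)(C(C)C)C(C)C)ccc1O[Si](C(C)C)(C(C)C)C(C)C | intermediate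
19 | (E)-3-[(2R,3S)-2-(4-hydroxy-3-methoxyphenyl)-3-(hydroxymethyl)-7-methoxy-2,3-dihydrobenzofuran-5-yl]acrylic acid | COc1cc([C@@H]2Oc3c(OC)cc(/C=C/C(=O)O)cc3[C@H]2CO)ccc1O | target

---

**Totals**
Total steps: 11. Longest linear sequence: 10 (steps 2–11 from 2-furylacetic acid; the vanillin branch is also 10).

**Three steps most likely to fail, with fallbacks**
1. Step 7 (gold benzannulation). The benzylic alkynyl ether may ionise at C2–O or undergo sigmatropic/retro-ene loss of ketene before the furan attacks. Fallback: keep a one-step two-ring benzannulation but change partners to an intramolecular Dötz reaction. An anti-homopropargylic alcohol ArCH(OH)–CH(CH2OTIPS)–C≡CH (Marshall allenylzinc addition to 3) is attached through oxygen to a (1-methoxyvinyl)chromium carbene. Thermolysis gives the 7-methoxy-5-hydroxy-dihydrobenzofuran directly, and the 5-OH is converted to the triflate for a Heck reaction with acrylate.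
2. Step 6 (alkynyl ether formation). The potassium alkoxide may trigger 1,5-O→O TIPS migration, and the product is thermally labile. Fallback: avoid the free alkoxide by going through the formate: formylate 9, convert to the 2,2-dibromovinyl ether with CBr4/PPh3, then treat with n-BuLi to give the lithium alkynyl ether and protonate.
3. Step 9 (site-selective C–H borylation on an electron-rich, hindered arene). Fallback: carry the C5 carbon from the start instead of functionalising late. Use a 4-(1,3-dioxolan-2-yl)furan-2-ylacetic acid, made from 3-furaldehyde by C5-selective lithiation of its lithium morpholide adduct, in steps 2–8. After the gold step and methylation, acid unmasks the 5-aldehyde and a Knoevenagel–Doebner condensation with malonic acid gives the (E)-acrylic acid.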